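**Pooled constant.** 1.54 is the equilibrium constant of the coupling when target and isomer of the product count as one pool and substrate and dormant form as another: 1.16 times one plus 0.89, over one plus 0.421.

    substrate + coupling partner ⇌ target + by-product (K1 = 1.16, k1 = 8.83 × 10⁻⁴ /M/s)
    substrate ⇌ dormant form (K2 = 0.421, k2 = 6.47 × 10⁻⁴ /s)
    target ⇌ isomer of the product (K3 = 0.89, k3 = 0.00326 /s)

substrate 1.8 M; coupling partner 1.08 M; time 10 h

- at 10 h, what has stopped the reaction, if anything has (all of the substrate has reacted / it is still moving / forward and back rates have come level / the coupling partner has run out first)
- the target standing at 10 h, as a percentage of the substrate charged
- the isomer of the product standing at 10 h, as a percentage of the substrate charged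

- the reaction counts as stopped when no species that holds the substrate changes by six tenths of a point or more over the second half of the time
- run time (flask): 10 h

**The reckoning.** Once every step stands level, the square of the by-product equals 1.54 times the substrate pool left times the coupling partner left. This quadratic gives 0.742 M of by-product. The coupling partner, the limiting reagent, keeps 0.338 M. The pool splits one to 0.89, so target comes to 21.8% and isomer of the product to 19.4%.

**Two clocks.** Whether 10 h is enough can be counted in two ways. At its opening rate, the coupling makes that by-product in 0.120 h. Near the end, with the pools formed, the remaining gap shrinks with a time constant of 0.190 h. The two part, and the opening clock is the one that cheats, because it keeps constant a rate that falls as the charges are used and the back reaction grows; the longer time is the one to count with. Even so, 10 h holds 52.6 such constants, and the relaxation half-life of substrate and dormant form by their own step, 0.0882 h, is also far shorter than 10 h. With the time constant far shorter than the run, the flask should therefore be under thermodynamic control.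

**The forecast.** Its verdict is that forward and back rates have come level, with 21.8% of target and 19.4% of isomer of the product, on the ground that “the flask is fully at equilibrium”. The reckoning above gives the same.

**The simulation.** In the flask at the asked time, forward and back rates have come level, and it stands at 21.8% of target and 19.4% of isomer of the product.

**Time against conversion.** This flask reaches nineteen twentieths of its conversion by 0.367 h, much earlier than 10 h, and its shares move 0 percentage points over the second half of the time. The pool quotient read from its state at 10.0 h is 1.54, level with 1.54.

**Leaner flask.** For a neighbour flask charged with 0.72 M of substrate, 1.54 gives 0.476 M of by-product, hence 35.0% of target and 31.1% of isomer of the product, in percent of its own substrate charge. The simulation of that neighbour flask gives 35.0% and 31.2%.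

The rate constants stand for no real mixture; the flask was simulated.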